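**Assumption:** side-chain carbons are labelled C1'–C16' from the benzylic carbon, and reagents without a compound number are bought.

## Retrosynthetic overview

1. The hydroquinone is unmasked last from its dimethyl ether. The C5' acetate and the C13'=C14' enone (cross-metathesis of a vinyl ketone) are installed just before.
2. Key disconnection C9'–C10': the terminal vinyl group of a dienol is hydrozirconated and joined under blue light and nickel to methyl (2R)-3-bromo-2-methylpropanoate, which brings C11'.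
3. C1'–C2' and the C3' methyl: zirconium-catalysed carboalumination of a homopropargylic alcohol, then palladium coupling with a benzylic bromide. C3'–C4': acetylide opening of a dienyl epoxide.
4. C5' is bought in (R)-glycidol, which is elaborated by oxidation/Wittig (E-enal) and methylenation.
5. No ring is formed: the arene comes from 2,6-dimethylhydroquinone and the epoxide from glycidol.

## Route

Step 1
Reactants: 1 2,6-dimethylbenzene-1,4-diol
Product: 2 2,5-dimethoxy-1,3-dimethylbenzene
Conditions: MeI, K2CO3, acetone, reflux, N2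
Reagents that add atoms: iodomethane, CI
Why: Williamson etherification of both phenols masks the hydroquinone as the dimethyl ether, which survives the organometallic steps and is cleaved oxidatively at the end.

Step 2
Reactants: 2 2,5-dimethoxy-1,3-dimethylbenzene
Product: 3 1-(bromomethyl)-2,5-dimethoxy-3-methylbenzene
Conditions: NBS (1.0 equiv), AIBN (cat.), PhCF3, 80 °C
Reagents that add atoms: N-bromosuccinimide, O=C1CCC(=O)N1Br
Why: Wohl–Ziegler radical bromination in a non-polar solvent brominates one of the two equivalent benzylic methyl groups, giving the 1,2,3,5-substitution pattern of the target without any ring regiochemistry problem.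

Step 3
Reactants: 4 (R)-glycidol
Product: 6 (2E)-2-methyl-3-[(2R)-oxiran-2-yl]prop-2-enal, via (2S)-oxirane-2-carbaldehyde 5 (not isolated)
Conditions: TEMPO (10 mol%), PhI(OAc)2, CH2Cl2, rt; then Ph3P=C(Me)CHO, 40 °C
Reagents that add atoms: 2-(triphenyl-λ5-phosphanylidene)propanal, CC(C=O)=P(c1ccccc1)(c1ccccc1)c1ccccc1
Why: TEMPO/PhI(OAc)2 oxidation gives the non-enolisable epoxy aldehyde, which is trapped in the same flask by a stabilised Wittig ylide to give the E-trisubstituted enal (C6'=C7'); the bought stereocentre (later C5') is not touched.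

Step 4
Reactants: 6 (2E)-2-methyl-3-[(2R)-oxiran-2-yl]prop-2-enal
Product: 7 (2R)-2-[(1E)-2-methylbuta-1,3-dien-1-yl]oxirane
Conditions: Ph3PCH3Br, KOt-Bu, THF, 0 °C; then 6, −78 → 0 °C
Reagents that add atoms: methyltriphenylphosphonium bromide, C[P+](c1ccccc1)(c1ccccc1)c1ccccc1.[Br-]
Why: Wittig methylenation adds C9' as a terminal vinyl group; the epoxide and the E-alkene are inert to the ylide at low temperature.

Step 5
Reactants: 7 (2R)-2-[(1E)-2-methylbuta-1,3-dien-1-yl]oxirane
Product: 8 (3E,5S)-3-methylocta-1,3-dien-7-yn-5-ol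
Conditions: LiC≡CH·H2NCH2CH2NH2, DMSO, rt; H2O
Reagents that add atoms: lithium acetylide ethylenediamine complex, [Li]C#C.NCCN
Why: SN2 opening of the epoxide by the hard acetylide at the unhindered terminal carbon (C4') leaves the C5'–O bond intact, so the glycidol centre becomes the (S)-carbinol with retention of its spatial arrangement.

Step 6
Reactants: 8 (3E,5S)-3-methylocta-1,3-dien-7-yn-5-ol; 3 1-(bromomethyl)-2,5-dimethoxy-3-methylbenzene
Product: 10 (3E,5S,7E)-9-(2,5-dimethoxy-3-methylphenyl)-3,7-dimethylnona-1,3,7-trien-5-ol, via alkenyldimethylalane 9 (not isolated)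
Conditions: AlMe3 (3 equiv), Cp2ZrCl2 (25 mol%), CH2Cl2, 0 °C → rt; then 3, Pd(PPh3)4 (5 mol%), THF, rt; aq. NH4Cl
Reagents that add atoms: trimethylaluminium, C[Al](C)C
Why: Negishi zirconium-catalysed syn-carboalumination of the terminal alkyne (as its aluminium alkoxide) puts the methyl on C3' and aluminium on C2' with E geometry, and palladium-catalysed coupling of the alkenylalane with the benzylic bromide forms C1'–C2' with retention.

Step 7
Reactants: 10 (3E,5S,7E)-9-(2,5-dimethoxy-3-methylphenyl)-3,7-dimethylnona-1,3,7-trien-5-ol; 11 methyl (2R)-3-bromo-2-methylpropanoate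
Product: 13 methyl (2S,6E,8S,10E)-12-(2,5-dimethoxy-3-methylphenyl)-8-hydroxy-2,6,10-trimethyldodeca-6,10-dienoate, via homoallylzirconocene chloride 12 (not isolated)
Conditions: Cp2Zr(H)Cl (2.2 equiv), THF, rt, dark; then 11 (2 equiv), NiCl2(dme) (10 mol%), 4,4'-di-tert-butyl-2,2'-bipyridine (12 mol%), 450 nm LEDs, rt; aq. NH4Cl
Reagents that add atoms: none
Why: Proposed new method: a one-pot anti-Markovnikov hydroalkylation of the terminal vinyl group of a 2-substituted 1,3-diene, in which Cp2Zr(H)Cl first converts the hydroxyl into a zirconium alkoxide and then adds 1,2 across the least hindered C=C to give the primary homoallylic alkylzirconocene 12; under 450 nm light the Zr–C bond of this tetravalent zirconium alkyl homolyses to the primary C9' radical and trivalent zirconium, which reduces the nickel dichloride to low-valent nickel; monovalent nickel abstracts bromine from 11 to give the C10' radical, nickel captures both alkyl groups, and the trivalent dialkylnickel reductively eliminates the C9'–C10' bond faster than β-hydride elimination, so C5' and the bought C11' centre (β to the reacting carbon) keep their configuration and the C6'=C7' geometry is untouched; the closest known reaction types are the nickel-catalysed alkyl–alkyl Negishi coupling and light-driven nickel couplings of alkylzirconocenes with organic halides, neither shown for a diene-derived homoallylzirconocene or a β-branched β-ester alkyl bromide.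

Step 8
Reactants: 13 methyl (2S,6E,8S,10E)-12-(2,5-dimethoxy-3-methylphenyl)-8-hydroxy-2,6,10-trimethyldodeca-6,10-dienoate
Product: 15 (4S,8E,10S,12E)-14-(2,5-dimethoxy-3-methylphenyl)-10-hydroxy-4,8,12-trimethyltetradeca-1,8,12-trien-3-one, via Weinreb amide 14 (not isolated)
Conditions: MeNH(OMe)·HCl, i-PrMgCl, THF, −20 °C; then CH2=CHMgBr, 0 °C; inverse quench into cold aq. HCl
Reagents that add atoms: vinylmagnesium bromide, C=C[Mg]Br
Why: Weinreb ketone synthesis run in one flask: the magnesium amide converts the ester into the N-methoxy-N-methylamide without enolising C11', and the chelated tetrahedral adduct with the vinyl Grignard reagent releases the vinyl ketone only on acidic quench.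

Step 9
Reactants: 15 (4S,8E,10S,12E)-14-(2,5-dimethoxy-3-methylphenyl)-10-hydroxy-4,8,12-trimethyltetradeca-1,8,12-trien-3-one; 16 2-methylbut-3-en-2-ol
Product: 17 (3E,6S,10E,12S,14E)-16-(2,5-dimethoxy-3-methylphenyl)-2,12-dihydroxy-2,6,10,14-tetramethylhexadeca-3,10,14-trien-5-one
Conditions: 16 (10 equiv), second-generation Hoveyda–Grubbs catalyst [RuCl2(H2IMes)(=CH-C6H4-2-O-i-Pr)] (5 mol%), CH2Cl2, 40 °C
Reagents that add atoms: none
Why: Olefin cross-metathesis of the terminal enone with the tertiary allylic alcohol gives only the E-γ-hydroxy enone (C13'=C14'); the two trisubstituted alkenes are too hindered to react and the neutral conditions do not epimerise C11'.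

Step 10
Reactants: 17 (3E,6S,10E,12S,14E)-16-(2,5-dimethoxy-3-methylphenyl)-2,12-dihydroxy-2,6,10,14-tetramethylhexadeca-3,10,14-trien-5-one
Product: 18 (2E,5S,6E,11S,13E)-1-(2,5-dimethoxy-3-methylphenyl)-15-hydroxy-3,7,11,15-tetramethyl-12-oxohexadeca-2,6,13-trien-5-yl acetate
Conditions: Ac2O, pyridine, DMAP (cat.), CH2Cl2, 0 °C
Reagents that add atoms: acetic anhydride, CC(=O)OC(C)=O
Why: DMAP-catalysed acylation acetylates the secondary allylic C5' alcohol with retention, while the tertiary C15' alcohol does not react at 0 °C.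

Step 11
Reactants: 18 (2E,5S,6E,11S,13E)-1-(2,5-dimethoxy-3-methylphenyl)-15-hydroxy-3,7,11,15-tetramethyl-12-oxohexadeca-2,6,13-trien-5-yl acetate
Product: 20 (2E,5S,6E,11S,13E)-1-(2,5-dihydroxy-3-methylphenyl)-15-hydroxy-3,7,11,15-tetramethyl-12-oxohexadeca-2,6,13-trien-5-yl acetate, via benzoquinone 19 (not isolated)
Conditions: (NH4)2Ce(NO3)6 (2.2 equiv), MeCN/H2O, 0 °C, 15 min; then aq. Na2S2O4, EtOAc, rt
Reagents that add atoms: water, O
Why: Oxidative demethylation of the 1,4-dimethoxyarene gives the para-quinone (standard for prenylated quinones; acetate, enone and alkenes survive), and dithionite reduction in the same work-up gives the hydroquinone target.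

## Compound list

1 | 2,6-dimethylbenzene-1,4-diol | Cc1cc(O)cc(C)c1O | starting material
2 | 2,5-dimethoxy-1,3-dimethylbenzene | COc1cc(C)c(OC)c(C)c1 | intermediate
3 | 1-(bromomethyl)-2,5-dimethoxy-3-methylbenzene | COc1cc(C)c(OC)c(CBr)c1 | intermediate
4 | (R)-glycidol, [(2R)-oxiran-2-yl]methanol | OC[C@@H]1CO1 | starting material
5 | (2S)-oxirane-2-carbaldehyde | O=C[C@@H]1CO1 | intermediate
6 | (2E)-2-methyl-3-[(2R)-oxiran-2-yl]prop-2-enal | O=C/C(C)=C/[C@@H]1CO1 | intermediate
7 | (2R)-2-[(1E)-2-methylbuta-1,3-dien-1-yl]oxirane | C=C/C(C)=C/[C@@H]1CO1 | intermediate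
8 | (3E,5S)-3-methylocta-1,3-dien-7-yn-5-ol | C#CC[C@H](O)/C=C(C)/C=C | intermediate
9 | dimethyl[(1E,4S,5E)-4-[(dimethylalumanyl)oxy]-2,6-dimethylocta-1,5,7-trien-1-yl]alumane | C[Al](C)/C=C(\C)C[C@H](O[Al](C)C)/C=C(C)/C=C | intermediate
10 | (3E,5S,7E)-9-(2,5-dimethoxy-3-methylphenyl)-3,7-dimethylnona-1,3,7-trien-5-ol | COc1cc(C)c(OC)c(C/C=C(\C)C[C@H](O)/C=C(C)/C=C)c1 | intermediate
11 | methyl (2R)-3-bromo-2-methylpropanoate | BrC[C@H](C)C(=O)OC | starting material
12 | chlorobis(cyclopentadienyl)zirconium (3E,5S,7E)-9-(2,5-dimethoxy-3-methylphenyl)-3,7-dimethylnona-3,7-dien-1-yl species, O5 bound to a second Cp2ZrCl unit | COc1cc(C)c(OC)c(C/C=C(\C)C[C@H](O[Zr](Cl)(C2C=CC=C2)C2C=CC=C2)/C=C(\C)CC[Zr](Cl)(C2C=CC=C2)C2C=CC=C2)c1 | intermediate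
13 | methyl (2S,6E,8S,10E)-12-(2,5-dimethoxy-3-methylphenyl)-8-hydroxy-2,6,10-trimethyldodeca-6,10-dienoate | COc1cc(C)c(OC)c(C/C=C(\C)C[C@H](O)/C=C(\C)CCC[C@H](C)C(=O)OC)c1 | intermediate
14 | (2S,6E,8S,10E)-12-(2,5-dimethoxy-3-methylphenyl)-8-hydroxy-N-methoxy-N,2,6,10-tetramethyldodeca-6,10-dienamide | COc1cc(C)c(OC)c(C/C=C(\C)C[C@H](O)/C=C(\C)CCC[C@H](C)C(=O)N(C)OC)c1 | intermediate
15 | (4S,8E,10S,12E)-14-(2,5-dimethoxy-3-methylphenyl)-10-hydroxy-4,8,12-trimethyltetradeca-1,8,12-trien-3-one | COc1cc(C)c(OC)c(C/C=C(\C)C[C@H](O)/C=C(\C)CCC[C@H](C)C(=O)C=C)c1 | intermediate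
16 | 2-methylbut-3-en-2-ol | CC(C)(O)C=C | starting material
17 | (3E,6S,10E,12S,14E)-16-(2,5-dimethoxy-3-methylphenyl)-2,12-dihydroxy-2,6,10,14-tetramethylhexadeca-3,10,14-trien-5-one | COc1cc(C)c(OC)c(C/C=C(\C)C[C@H](O)/C=C(\C)CCC[C@H](C)C(=O)/C=C/C(C)(C)O)c1 | intermediate
18 | (2E,5S,6E,11S,13E)-1-(2,5-dimethoxy-3-methylphenyl)-15-hydroxy-3,7,11,15-tetramethyl-12-oxohexadeca-2,6,13-trien-5-yl acetate | COc1cc(C)c(OC)c(C/C=C(\C)C[C@H](OC(C)=O)/C=C(\C)CCC[C@H](C)C(=O)/C=C/C(C)(C)O)c1 | intermediate
19 | (2E,5S,6E,11S,13E)-15-hydroxy-3,7,11,15-tetramethyl-1-(5-methyl-3,6-dioxocyclohexa-1,4-dien-1-yl)-12-oxohexadeca-2,6,13-trien-5-yl acetate | CC1=CC(=O)C=C(C/C=C(\C)C[C@H](OC(C)=O)/C=C(\C)CCC[C@H](C)C(=O)/C=C/C(C)(C)O)C1=O | intermediate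
20 | (2E,5S,6E,11S,13E)-1-(2,5-dihydroxy-3-methylphenyl)-15-hydroxy-3,7,11,15-tetramethyl-12-oxohexadeca-2,6,13-trien-5-yl acetate | CC(=O)O[C@H](/C=C(\C)CCC[C@H](C)C(=O)/C=C/C(C)(C)O)C/C(C)=C/Cc1cc(O)cc(C)c1O | target

## Step count and risks

Total: 11 steps. Longest linear sequence: 9 steps (4 → 20, steps 3 to 11).

**Step 7 (the new light-driven zirconium/nickel alkyl–alkyl coupling).** Risks are isomerisation of the homoallyl zirconocene to an allyl species, β-hydride elimination at nickel (loss of 11 as methacrylate or erosion at C11'), and low cross-selectivity. The fallback uses known chemistry, sets out from 10 and comes back at 13. Compound 10 is hydroborated at the terminal vinyl group with 9-BBN (2.2 equiv, the first equivalent being spent on the hydroxyl) to the B-alkyl borane 9-[(3E,5S,7E)-5-(9-borabicyclo[3.3.1]nonan-9-yloxy)-9-(2,5-dimethoxy-3-methylphenyl)-3,7-dimethylnona-3,7-dien-1-yl]-9-borabicyclo[3.3.1]nonane F1. Treatment with I2 and NaOMe in MeOH gives the primary iodide (2E,5S,6E)-1-(2,5-dimethoxy-3-methylphenyl)-9-iodo-3,7-dimethylnona-2,6-dien-5-ol F2. Separately, 11 is converted with zinc dust and LiCl in THF into [(2R)-3-methoxy-2-methyl-3-oxopropyl]zinc bromide F3. F3 (3 equiv) is coupled with F2 under Ni(acac)2, 4-fluorostyrene and Bu4NI in THF/NMP at −5 °C (nickel-catalysed alkyl–alkyl Negishi coupling) to give 13.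

**Step 3 (one-flask oxidation/Wittig).** Glycidaldehyde 5 is volatile and prone to polymerise, and the formyl ylide is sluggish. The fallback sets out from 4 and comes back at 6. After the same oxidation, 5 is trapped with the more nucleophilic Ph3P=C(Me)CO2Et to give ethyl (2E)-2-methyl-3-[(2R)-oxiran-2-yl]prop-2-enoate F4. Reduction with i-Bu2AlH in CH2Cl2 at −78 °C gives (2E)-2-methyl-3-[(2R)-oxiran-2-yl]prop-2-en-1-ol F5, and MnO2 in CH2Cl2 oxidises this allylic alcohol to 6.

**Step 2 (benzylic bromination of an electron-rich arene).** Ring bromination and double bromination can compete. The fallback sets out from 2 and comes back at 3. One methyl group is oxidised by DDQ in aqueous acetic acid (electron-transfer benzylic oxidation) to 2,5-dimethoxy-3-methylbenzaldehyde F6. NaBH4 in MeOH gives (2,5-dimethoxy-3-methylphenyl)methanol F7, and PBr3 in Et2O at 0 °C gives 3.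

## Further compounds

F1 | step 7 | 9-[(3E,5S,7E)-5-(9-borabicyclo[3.3.1]nonan-9-yloxy)-9-(2,5-dimethoxy-3-methylphenyl)-3,7-dimethylnona-3,7-dien-1-yl]-9-borabicyclo[3.3.1]nonane | COc1cc(C)c(OC)c(C/C=C(\C)C[C@H](OB2C3CCCC2CCC3)/C=C(\C)CCB2C3CCCC2CCC3)c1
F2 | step 7 | (2E,5S,6E)-1-(2,5-dimethoxy-3-methylphenyl)-9-iodo-3,7-dimethylnona-2,6-dien-5-ol | COc1cc(C)c(OC)c(C/C=C(\C)C[C@H](O)/C=C(\C)CCI)c1
F3 | step 7 | [(2R)-3-methoxy-2-methyl-3-oxopropyl]zinc bromide | Br[Zn]C[C@H](C)C(=O)OC
F4 | step 3 | ethyl (2E)-2-methyl-3-[(2R)-oxiran-2-yl]prop-2-enoate | CCOC(=O)/C(C)=C/[C@@H]1CO1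
F5 | step 3 | (2E)-2-methyl-3-[(2R)-oxiran-2-yl]prop-2-en-1-ol | OC/C(C)=C/[C@@H]1CO1
F6 | step 2 | 2,5-dimethoxy-3-methylbenzaldehyde | COc1cc(C)c(OC)c(C=O)c1
F7 | step 2 | (2,5-dimethoxy-3-methylphenyl)methanol | COc1cc(C)c(OC)c(CO)c1
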